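The pitfall in these flasks was to give each run one first-order constant and then treat that constant as the chemistry. In each run, starting material turns into target, with free catalyst charged at the start.

| flask | starting material | free catalyst | time |
|---|---|---|---|
| west | 80.0 mM | 8.00 mM |  |
| south-west | 32.0 mM | 8.00 mM |  |
| south-east | 160 mM | 8.00 mM |  |
| south | 80.0 mM | 12.0 mM |  |
| north-east | 80.0 mM | 24.0 mM | 3.4 min |

| run | time / min | [starting material] / mM |
|---|---|---|
| west run | 0.57 | 74.1 |
| west run | 1.1 | 64.6 |
| west run | 1.7 | 54.0 |
| west run | 2.3 | 44.3 |
| west run | 2.8 | 37.2 |
| west run | 3.4 | 31.2 |
| south-west run | 0.57 | 29.0 |
| south-west run | 1.1 | 26.9 |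
| south-west run | 1.7 | 24.2 |
| south-west run | 2.3 | 21.3 |
| south-west run | 2.8 | 18.6 |
| south-west run | 3.4 | 16.6 |
| south-east run | 0.57 | 149.5 |
| south-east run | 1.1 | 131.4 |
| south-east run | 1.7 | 108.9 |
| south-east run | 2.3 | 88.2 |
| south-east run | 2.8 | 72.5 |
| south-east run | 3.4 | 57.3 |
| south run | 0.57 | 72.5 |
| south run | 1.1 | 59.7 |
| south run | 1.7 | 46.5 |
| south run | 2.3 | 35.9 |
| south run | 2.8 | 30.2 |
| south run | 3.4 | 24.0 |

(each reading ± 0.4 mM)

* order of the initial rate in [starting material], near the charge of the west run, the rate being that where two percent of its starting material are target (one fixed amount of target, the same in the runs compared)
* order of the initial rate in [free catalyst], near the charge of the west run, the rate being that where two percent of its starting material are target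
* the south-west run starts with 48.0 mM less of starting material than the west run, and with no target. Compared where both hold the same amount of starting material, once fifteen percent of what the south-west run was charged with has turned into target, is the south-west run faster, slower or alike (within a tenth)?
* starting material in the north-east run at 3.4 min, as a share of the starting material charged

- Overall: starting material -> target, with free catalyst as catalyst.
- Constant volume, constant temperature.
- The analysis sees a species whether free or bound.
- An order is taken over about fifteen percent of the charge, up and down.

My bench rule was the mean constant, the natural logarithm of charge over last reading, divided by the time of that reading; it is a pseudo-first-order constant averaged over the run. The west run gave 0.277 min⁻¹ and the south run 0.354 min⁻¹. So 1.50 times the catalyst raised the constant by 1.28 times, a whole-run exponent of 0.606. Carried to the north-east charge, that exponent gave 0.539 min⁻¹, and so 16.0% of the starting material left at 3.4 min.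

The border showed in a ratio. Over its first interval the west run read only 0.134 min⁻¹, about half of its mean constant. The mean therefore says little about early rates, and I did not take the orders from it. It was still usable for the share asked, since the asked time equals the time of the last reading, and the slow start is averaged into the constant over that same span. Nor was it a true constant across charges: the south-west run gave 0.193 min⁻¹ and the south-east run 0.302 min⁻¹.

The forecast, which held that “the reaction speeds up as target builds”, gave 0.75 (0.55 to 0.95) for the order in starting material and 0.65 (0.45 to 0.85) for the order in catalyst. It called the south-west run slower and put the north-east share at 15% (10% to 21%), against my 16.0%.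

The flask gave initial orders of 0.64 in starting material and 0.45 in free catalyst, a south-west run that was slower at equal starting material, with a rate ratio to the west run of 0.76, and 18.7% of the charge left in the north-east run, a mean constant of 0.494 min⁻¹ against my 0.539 min⁻¹.

active catalyst + starting material ⇌ catalyst-substrate complex, settled at all times (4.110 M⁻¹); catalyst-substrate complex + starting material ⇌ doubly bound catalyst, settled at all times (40.50 M⁻¹); doubly bound catalyst → target + catalyst-substrate complex (9.180 min⁻¹); starting material → target (0.04398 min⁻¹); free catalyst → active catalyst (0.9960 min⁻¹) The early catalyst order stood at 0.45 because free catalyst becomes active catalyst slowly; the simulated run with that step made instant gives 0.80. The mean constant of the south-east run promised a quarter of its charge turned into target by 0.953 min, but that run reached it at 1.42 min.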